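(The data were generated by integration on assumed constants, noise included.)

I took free Z plus J to stay equal to the Z charged, though no run read Z: the maple readings levelled at 0.191 mM of J against 0.19 mM of Z charged.

| flask | G | Z | temperature | remark | time |
|---|---|---|---|---|---|
| alder | 0.13 mM | 0.19 mM | −12 °C | run made earlier |  |
| maple | 0.30 mM | 0.19 mM | 15 °C | run made earlier |  |
| south-west | 0.20 mM | 0.190 mM | 25 °C |  | 15 min |
| north-east | 0.20 mM | 0.190 mM |  | at −25 °C until 10 min, from then on at 25 °C | 15 min |
| north | 0.20 mM | 0.190 mM | −25 °C |  | 15 min |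
| west | 0.20 mM | 0.190 mM | 0 °C |  | 15 min |

| run | time / min | J / % |
|---|---|---|
| alder | 6.00 | 1.4 |
| alder | 8.00 | 1.6 |
| alder | 12.0 | 3.0 |
| alder | 20.0 | 5.2 |
| alder | 30.0 | 7.1 |
| alder | 50.0 | 10.7 |
| alder | 80.0 | 17.0 |
| maple | 1.50 | 13.9 |
| maple | 2.00 | 17.0 |
| maple | 3.00 | 25.2 |
| maple | 5.00 | 37.6 |
| maple | 8.00 | 51.4 |
| maple | 12.0 | 63.5 |
| maple | 20.0 | 63.5 |

(scatter of a reading: 0.5 percentage points)



1. which flask leads in amount of J, in percent of the G charged ("all alike" within 1.5 percentage points) (south-west / north-east / north / west / all alike)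
2. how much J is there at the end, in percent of the G charged: south-west
3. how much J is there at the end, in percent of the G charged: north-east
4. how much J is there at the end, in percent of the G charged: north
5. how much J is there at the end, in percent of the G charged: west

So with 0.20 mM of G and 0.190 mM of Z, I set a ceiling on J of 95.0%. Below that ceiling I read J as a first-order fall of G. Maple at 5.00 min gave a rate constant of 0.0943 min⁻¹, and alder at 80.0 min gave 0.002329 min⁻¹.

From these two I took the warming scale, the logarithm of their ratio divided by the difference of the inverse absolute temperatures, which is the activation energy divided by the gas constant: 10300 K. Multiplying that scale by the change in inverse temperature gives the logarithm of the change in rate.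

It gave 0.313 min⁻¹ at 25 °C and 2.941 × 10⁻⁴ min⁻¹ at −25 °C. In north-east the cold stretch counted for less than the warm one, so I reckoned 79.1% of J there.

The forecast named south-west as leader, with 95% there, 79% in north-east, 0.5% in north and 18% in west. Its ground for the ceiling was: “That is all the Z, so G and Z react 1:1 and the reaction stops when Z runs out.”

The flasks gave south-west as leader, with 90.3% there, 76.8% in north-east, 0.417% in north and 17.8% in west.

    G ⇌ D + E (K = 1.10 × 10⁻⁶ M, k = 0.00547 s⁻¹, Ea = 87.0 kJ mol⁻¹, ΔH = −6.00 kJ mol⁻¹)
    G + E → X (k = 6.49 M⁻¹ s⁻¹, Ea = 36.0 kJ mol⁻¹)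
    Z + D → J (k = 5.79 × 10⁵ M⁻¹ s⁻¹, Ea = 28.0 kJ mol⁻¹)
    (constants at 25 °C)

In north the warming scale gave G a half-life of 39.3 h. In north at 7.50 min, the half-life of G by the forward rate of the step from G to D + E alone stood at 41 h, while its half-life by the step from G + E to X was 1300 h, longer. West left to 150 min shows what would part from the forecast's reckoning: it held 68.6% of J and 26.5% of X, with J below the ceiling of 95.0%.

For north's neighbour at −10 °C, with the same charges and time, the scale gave 4.61% of J. The computed flask held 4.51%.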